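## Retrosynthetic overview

1. Target 28 ⇐ 2α,3α-diol 24 (acylation of the equatorial O2 with an angelic mixed anhydride, then removal of the C13 silyl ether) ⇐ C2=C3 silyl enol ether 21 (α-face oxidation at C2, hydride to C3) ⇐ C20 acid 19.
2. Strategic feature: quaternary C10 carries the oxidised carbon C20, is bonded to the C9 methine, and the ring B alkene C7=C8 (with the C17 methyl) begins one bond further on. C20–C10–C9–C8=C7 is thus a γ,δ-unsaturated acid; breaking C9–C10 and joining C20 to an oxygen on C7 gives a ring A-fused δ-lactone with an (E)-alkenyl group on C7 (ester-enolate Claisen retron).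
3. Ring A of that lactone ⇐ double Michael annulation of the dienolate of isopropyl vinyl ketone onto 6-alkenyl-5,6-dihydropyran-2-one 10 ⇐ acrylate ring-closing metathesis of homoallylic alcohol 7 ⇐ enal 4 ⇐ (R)-linalool (source of C13).
4. Order of ring formation: δ-lactone (metathesis), then ring A (annulation), then ring B (Claisen rearrangement, which opens the lactone).

Key step: step 10

Remark: atoms carry the labdane numbers of the target (decalin C1–C10, side chain C11–C16 with carbinol C13, C17 on C8, C18/C19 on C4, C20 on C10); α/β refer to the usual drawing with C20 β.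
Remark: commercial (R)-(−)-linalool of high enantiomeric purity is assumed.
Remark: lactone 16 is drawn with H10 cis to H5; the C10 epimer would serve equally, because C10 becomes trigonal in step 9.

## Route

Step 1
Reactants: 1 (R)-linalool
Product: 2 (3R)-3,7-dimethyl-3-(triethylsilyloxy)octa-1,6-diene
Conditions: Et3SiOTf, 2,6-lutidine, CH2Cl2, −78 → 0 °C
Reagents that add atoms: triethylsilyl triflate, CC[Si](CC)(CC)OS(=O)(=O)C(F)(F)F
Why: Silylation of the hindered tertiary allylic alcohol needs the silyl triflate with a hindered pyridine base; C13 is untouched and the ether masks the alcohol through the later enolate, hydride and metathesis steps.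

Step 2
Reactants: 2 (3R)-3,7-dimethyl-3-(triethylsilyloxy)octa-1,6-diene
Product: 3 (2E,6R)-2,6-dimethyl-6-(triethylsilyloxy)octa-2,7-dien-1-ol
Conditions: SeO2 (0.2 equiv), t-BuOOH, salicylic acid (cat.), CH2Cl2, rt
Reagents that add atoms: selenium dioxide (oxygen-transfer catalyst), O=[Se]=O; tert-butyl hydroperoxide (terminal oxidant), CC(C)(C)OO
Why: SeO2-catalysed allylic hydroxylation (ene reaction, then [2,3]-sigmatropic shift) should functionalise the (E)-methyl group of the trisubstituted alkene selectively, the vinyl group having no allylic hydrogen; any enal formed alongside converges in step 3.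

Step 3
Reactants: 3 (2E,6R)-2,6-dimethyl-6-(triethylsilyloxy)octa-2,7-dien-1-ol
Product: 4 (2E,6R)-2,6-dimethyl-6-(triethylsilyloxy)octa-2,7-dienal
Conditions: activated MnO2, CH2Cl2, rt
Reagents that add atoms: none
Why: MnO2 oxidises primary allylic alcohols selectively to enals without touching the silyl ether or isomerising the E alkene.

Step 4
Reactants: 4 (2E,6R)-2,6-dimethyl-6-(triethylsilyloxy)octa-2,7-dienal; 5 allylboronic acid pinacol ester
Product: 7 (4S,5E,9R)-5,9-dimethyl-9-(triethylsilyloxy)undeca-1,5,10-trien-4-ol, via pinacol borate ester 6 (not isolated)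
Conditions: 5 (1.3 equiv), (S)-3,3'-bis(2,4,6-triisopropylphenyl)-1,1'-binaphthyl-2,2'-diyl hydrogen phosphate (5 mol %), toluene, −30 °C; then H2O
Reagents that add atoms: none
Why: Chiral phosphoric acid-catalysed allylboration proceeds through a closed six-membered transition state; the (S)-catalyst is chosen to deliver the allyl group to the Si face of the enal and so set the C7 carbinol as S under catalyst control (remote C13 exerts no influence), and the borate ester is hydrolysed on work-up.

Step 5
Reactants: 7 (4S,5E,9R)-5,9-dimethyl-9-(triethylsilyloxy)undeca-1,5,10-trien-4-ol; 8 acryloyl chloride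
Product: 9 (4S,5E,9R)-5,9-dimethyl-9-(triethylsilyloxy)undeca-1,5,10-trien-4-yl acrylate
Conditions: Et3N, 4-(dimethylamino)pyridine (cat.), CH2Cl2, −20 → 0 °C
Reagents that add atoms: none
Why: Standard O-acylation of the secondary allylic alcohol with an acid chloride; the tertiary oxygen is silylated and cannot compete.

Step 6
Reactants: 9 (4S,5E,9R)-5,9-dimethyl-9-(triethylsilyloxy)undeca-1,5,10-trien-4-yl acrylate
Product: 10 (6S)-6-[(2E,6R)-6-methyl-6-(triethylsilyloxy)octa-2,7-dien-2-yl]-5,6-dihydro-2H-pyran-2-one
Conditions: second-generation Grubbs catalyst (H2IMes)(PCy3)Cl2Ru=CHPh (5 mol %), CH2Cl2 (0.005 M), 40 °C, short reaction time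
Reagents that add atoms: none
Why: Ring-closing metathesis should initiate at the unhindered allyl terminus and close onto the acrylate to give the six-membered unsaturated lactone with loss of ethylene; the vinyl group beside the quaternary silyloxy carbon and the trisubstituted alkene react far more slowly, and dilution with a short reaction time guards against cyclopentene-forming metathesis of the 1,6-diene.

Step 7
Reactants: 11 isopropyl vinyl ketone (4-methylpent-1-en-3-one)
Product: 12 4-methyl-3-(trimethylsilyloxy)penta-1,3-diene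
Conditions: Me3SiOTf, Et3N, Et2O, 0 °C
Reagents that add atoms: trimethylsilyl triflate, C[Si](C)(C)OS(=O)(=O)C(F)(F)F
Why: Soft enolisation of the vinyl ketone at its only α-CH gives the 2-silyloxy diene, a storable and regiodefined precursor of the cross-conjugated dienolate that avoids exposing the polymerisable enone to an amide base.

Step 8
Reactants: 12 4-methyl-3-(trimethylsilyloxy)penta-1,3-diene; 10 (6S)-6-[(2E,6R)-6-methyl-6-(triethylsilyloxy)octa-2,7-dien-2-yl]-5,6-dihydro-2H-pyran-2-one
Product: 16 ring A-fused δ-lactone triisopropylsilyl enol ether (cis-fused; 7α-alkenyl cis to H5), via lithium dienolate 13 (not isolated), via lactone enolate 14 (not isolated), via bicyclic ketone enolate 15 (not isolated)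
Conditions: 12 (1.3 equiv), MeLi, THF, 0 °C → rt; then 10, −78 → −20 °C; then i-Pr3SiOTf, −78 → 0 °C
Reagents that add atoms: triisopropylsilyl triflate, CC(C)[Si](OS(=O)(=O)C(F)(F)F)(C(C)C)C(C)C
Why: Methyllithium cleaves the Si–O bond to give the amine-free lithium dienolate, whose only nucleophilic carbon (future C4) adds in a Michael reaction to C5 of the lactone anti to the C7 alkenyl group (known trans preference of 6-substituted dihydropyranones), the lactone enolate then closes ring A by intramolecular Michael addition of C10 to the vinyl ketone terminus C1, and the regiodefined C3 enolate is trapped on oxygen; C5 is set by substrate control and the C10 configuration is immaterial.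

Step 9
Reactants: 16 ring A-fused δ-lactone triisopropylsilyl enol ether
Product: 17 cyclic tert-butyldimethylsilyl ketene acetal (C10=C20; 7-alkenyl cis to H5)
Conditions: LiN(i-Pr)2 (commercial solution), t-BuMe2SiCl, DMPU, THF, −78 → 0 °C; pentane, filtration, used crude
Reagents that add atoms: tert-butyldimethylsilyl chloride, CC(C)(C)[Si](C)(C)Cl
Why: The lactone has a single α-hydrogen (C10–H) and the ketone is masked as its enol ether, so amide base with silyl chloride present should give one cyclic ketene acetal by O-silylation of the lactone enolate (Ireland conditions), erasing the C10 centre.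

Step 10
Reactants: 17 cyclic tert-butyldimethylsilyl ketene acetal
Product: 19 (13R)-13-(triethylsilyloxy)-3-(triisopropylsilyloxy)labda-2,7,14-trien-20-oic acid (5α-H; 9α-H; 10β-CO2H), via tert-butyldimethylsilyl ester 18 (not isolated)
Conditions: toluene, 110 °C (sealed tube); then aq. LiOH, THF, 0 °C; NaH2PO4 to pH 5
Reagents that add atoms: none
Why: Heating the cyclic silyl ketene acetal should trigger a concerted suprafacial [3,3] shift over C10=C20–O–C7–C8=C9, in which the C9–C10 bond forms as the O–C7 bond breaks, the lactone carbonyl re-emerges as the C20 silyl ester (hydrolysed to the acid on work-up) and the alkene moves to C7=C8 with its C17 methyl. The closest known reaction type is the Ireland–Claisen rearrangement of lactone-derived silyl ketene acetals, which converts alkenyl lactones into cycloalkenecarboxylic acids. Ring B (C5–C6–C7–C8–C9–C10) is closed as a six-membered carbocycle by this pericyclic C–C bond formation, and because C7 and C10 are already tied by the C5–C6 bridge the six-atom array must pass through a boat, bicyclo[2.2.2]octane-like transition state. C10 is controlled by the C7 carbinol centre: its alkenyl group lies cis to H5, so C9 can reach only the α face of the ketene acetal, which leaves C20 β and anti to H5 (trans-decalin). C9 is controlled by the E geometry of the C8=C9 alkene within the enforced suprafacial boat, which places H9 α and the C11 chain β and equatorial, the C7 centre being consumed as its chirality is relayed. The step needs facial selectivity at C10 and C9 and no competing enolisation, both secured by the substrate (one α-hydrogen on the lactone, the C3 ketone masked as its enol ether, ring-enforced geometry), and carbonyl formation makes it irreversible.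

Step 11
Reactants: 19 (13R)-13-(triethylsilyloxy)-3-(triisopropylsilyloxy)labda-2,7,14-trien-20-oic acid
Product: 20 (13R)-13-(triethylsilyloxy)-3-(triisopropylsilyloxy)labda-2,7,14-trien-20-ol
Conditions: LiAlH4, THF, 0 °C → reflux; H2O, aq. NaOH work-up
Reagents that add atoms: none
Why: LiAlH4 reduces the hindered carboxylic acid to the neopentyl-type primary alcohol, while the silyl enol ether, the silyl ether and the unconjugated alkenes are inert to hydride.

Step 12
Reactants: 20 (13R)-13-(triethylsilyloxy)-3-(triisopropylsilyloxy)labda-2,7,14-trien-20-ol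
Product: 21 (13R)-13-(triethylsilyloxy)-3-(triisopropylsilyloxy)labda-2,7,14-trien-20-yl acetate
Conditions: Ac2O, pyridine, 4-(dimethylamino)pyridine (cat.), CH2Cl2, rt
Reagents that add atoms: acetic anhydride, CC(=O)OC(C)=O
Why: Nucleophile-catalysed acetylation of the only free hydroxyl; silyl enol ethers tolerate these conditions.

Step 13
Reactants: 21 (13R)-13-(triethylsilyloxy)-3-(triisopropylsilyloxy)labda-2,7,14-trien-20-yl acetate
Product: 23 (13R)-2α-hydroxy-3-oxo-13-(triethylsilyloxy)labda-7,14-dien-20-yl acetate, via silyloxy epoxide 22 (not isolated)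
Conditions: dimethyldioxirane (acetone solution, 1.05 equiv), CH2Cl2, −78 → −40 °C; then Bu4NF, AcOH, THF, −20 °C
Reagents that add atoms: dimethyldioxirane, CC1(C)OO1
Why: Rubottom-type oxidation: the electron-rich C2=C3 silyl enol ether should be epoxidised by the neutral dioxirane much faster than the C7=C8 alkene or the vinyl group, from the α face because the axial β groups on C10 (CH2OAc) and C4 (methyl) shield the β face; buffered fluoride then removes the silyl group from the labile silyloxy epoxide, which collapses to the ketone with the C2–O bond intact (2α-OH, equatorial), the tertiary alkyl silyl ether being far slower to cleave.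

Step 14
Reactants: 23 (13R)-2α-hydroxy-3-oxo-13-(triethylsilyloxy)labda-7,14-dien-20-yl acetate
Product: 24 (13R)-2α,3α-dihydroxy-13-(triethylsilyloxy)labda-7,14-dien-20-yl acetate
Conditions: LiBH(s-Bu)3 (2.5 equiv), THF, −78 °C; then H2O
Reagents that add atoms: none
Why: The bulky trialkylborohydride should attack the C3 ketone along the equatorial trajectory, as known for 4,4-dimethyl-3-keto terpenoids, giving the axial 3α-alcohol cis to the 2α-hydroxyl (substrate control); the acetate is not reduced at this temperature.

Step 15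
Reactants: 25 angelic acid ((Z)-2-methylbut-2-enoic acid)
Product: 26 angelic 2,4,6-trichlorobenzoic anhydride
Conditions: 2,4,6-trichlorobenzoyl chloride, Et3N, toluene, 0 °C → rt; filtration, used as solution
Reagents that add atoms: 2,4,6-trichlorobenzoyl chloride, O=C(Cl)c1c(Cl)cc(Cl)cc1Cl
Why: Acylation of the triethylammonium carboxylate by the hindered aroyl chloride gives the mixed anhydride (Yamaguchi-type activation) without a nucleophilic catalyst, so the Z alkene of the angeloyl group should not isomerise.

Step 16
Reactants: 24 (13R)-2α,3α-dihydroxy-13-(triethylsilyloxy)labda-7,14-dien-20-yl acetate; 26 angelic 2,4,6-trichlorobenzoic anhydride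
Product: 27 (13R)-20-acetoxy-3α-hydroxy-13-(triethylsilyloxy)labda-7,14-dien-2α-yl (Z)-2-methylbut-2-enoate
Conditions: 26 (1.5 equiv), Et3N, toluene, 75 °C
Reagents that add atoms: none
Why: The alcohol attacks the unhindered angeloyl carbonyl of the mixed anhydride (the aroyl carbonyl is shielded by two ortho chlorines); the equatorial secondary 2α-hydroxyl should react in preference to the axial 3α-hydroxyl flanked by the gem-dimethyl group, and leaving out 4-(dimethylamino)pyridine avoids Z to E isomerisation to the tiglate.

Step 17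
Reactants: 27 (13R)-20-acetoxy-3α-hydroxy-13-(triethylsilyloxy)labda-7,14-dien-2α-yl (Z)-2-methylbut-2-enoate
Product: 28 target CNP0171655.1, (13R)-20-acetoxy-3α,13-dihydroxylabda-7,14-dien-2α-yl (Z)-2-methylbut-2-enoate
Conditions: HF·pyridine, pyridine, THF, 0 °C → rt
Reagents that add atoms: none
Why: Buffered HF·pyridine cleaves the tertiary triethylsilyl ether without hydrolysing or migrating the acetate and angelate esters and without ionising the tertiary allylic alcohol.

## Compound list

1 | (R)-linalool, (3R)-3,7-dimethylocta-1,6-dien-3-ol | CC(C)=CCC[C@@](C)(O)C=C | starting material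
2 | (3R)-3,7-dimethyl-3-(triethylsilyloxy)octa-1,6-diene | CC(C)=CCC[C@@](C)(O[Si](CC)(CC)CC)C=C | intermediate
3 | (2E,6R)-2,6-dimethyl-6-(triethylsilyloxy)octa-2,7-dien-1-ol | OC/C(C)=C/CC[C@@](C)(O[Si](CC)(CC)CC)C=C | intermediate
4 | (2E,6R)-2,6-dimethyl-6-(triethylsilyloxy)octa-2,7-dienal | O=C/C(C)=C/CC[C@@](C)(O[Si](CC)(CC)CC)C=C | intermediate
5 | allylboronic acid pinacol ester | C=CCB1OC(C)(C)C(C)(C)O1 | starting material
6 | pinacol borate ester of alcohol 7 (not isolated) | C=CC[C@H](OB1OC(C)(C)C(C)(C)O1)/C(C)=C/CC[C@@](C)(O[Si](CC)(CC)CC)C=C | intermediate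
7 | (4S,5E,9R)-5,9-dimethyl-9-(triethylsilyloxy)undeca-1,5,10-trien-4-ol | C=CC[C@H](O)/C(C)=C/CC[C@@](C)(O[Si](CC)(CC)CC)C=C | intermediate
8 | acryloyl chloride | C=CC(=O)Cl | starting material
9 | (4S,5E,9R)-5,9-dimethyl-9-(triethylsilyloxy)undeca-1,5,10-trien-4-yl acrylate | C=CC(=O)O[C@@H](CC=C)/C(C)=C/CC[C@@](C)(O[Si](CC)(CC)CC)C=C | intermediate
10 | (6S)-6-[(2E,6R)-6-methyl-6-(triethylsilyloxy)octa-2,7-dien-2-yl]-5,6-dihydro-2H-pyran-2-one | O=C1C=CC[C@@H](/C(C)=C/CC[C@@](C)(O[Si](CC)(CC)CC)C=C)O1 | intermediate
11 | isopropyl vinyl ketone (4-methylpent-1-en-3-one) | C=CC(=O)C(C)C | starting material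
12 | 4-methyl-3-(trimethylsilyloxy)penta-1,3-diene | C=CC(O[Si](C)(C)C)=C(C)C | intermediate
13 | lithium 4-methylpenta-1,3-dien-3-olate (not isolated) | [Li+].[O-]C(C=C)=C(C)C | intermediate
14 | lithium lactone enolate after the first Michael addition; C4–C5 bond trans to the C7 alkenyl group, pendant vinyl ketone (not isolated) | [Li+].[O-]C1=C[C@H](C(C)(C)C(=O)C=C)C[C@@H](/C(C)=C/CC[C@@](C)(O[Si](CC)(CC)CC)C=C)O1 | intermediate
15 | lithium C3 enolate of the cis-fused keto lactone (not isolated) | O=C1O[C@H](/C(C)=C/CC[C@@](C)(O[Si](CC)(CC)CC)C=C)C[C@H]2C(C)(C)C([O-])=CC[C@@H]12.[Li+] | intermediate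
16 | 5,5-dimethyl-3-[(2E,6R)-6-methyl-6-(triethylsilyloxy)octa-2,7-dien-2-yl]-6-(triisopropylsilyloxy)-3,4,4a,5,8,8a-hexahydro-1H-isochromen-1-one; 3-alkenyl, H-4a and H-8a on the same face | O=C1O[C@H](/C(C)=C/CC[C@@](C)(O[Si](CC)(CC)CC)C=C)C[C@H]2C(C)(C)C(O[Si](C(C)C)(C(C)C)C(C)C)=CC[C@@H]12 | intermediate
17 | 1-(tert-butyldimethylsilyloxy)-5,5-dimethyl-3-[(2E,6R)-6-methyl-6-(triethylsilyloxy)octa-2,7-dien-2-yl]-6-(triisopropylsilyloxy)-4,4a,5,8-tetrahydro-3H-isochromene; 3-alkenyl cis to H-4a | CC(C)(C)[Si](C)(C)OC1=C2CC=C(O[Si](C(C)C)(C(C)C)C(C)C)C(C)(C)[C@@H]2C[C@@H](/C(C)=C/CC[C@@](C)(O[Si](CC)(CC)CC)C=C)O1 | intermediate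
18 | tert-butyldimethylsilyl ester of acid 19 (not isolated) | C=C[C@](C)(O[Si](CC)(CC)CC)CC[C@H]1C(C)=CC[C@H]2C(C)(C)C(O[Si](C(C)C)(C(C)C)C(C)C)=CC[C@]12C(=O)O[Si](C)(C)C(C)(C)C | intermediate
19 | (13R)-13-(triethylsilyloxy)-3-(triisopropylsilyloxy)labda-2,7,14-trien-20-oic acid (5α-H, 9α-H, 10β-CO2H) | C=C[C@](C)(O[Si](CC)(CC)CC)CC[C@H]1C(C)=CC[C@H]2C(C)(C)C(O[Si](C(C)C)(C(C)C)C(C)C)=CC[C@]12C(=O)O | intermediate
20 | (13R)-13-(triethylsilyloxy)-3-(triisopropylsilyloxy)labda-2,7,14-trien-20-ol | C=C[C@](C)(O[Si](CC)(CC)CC)CC[C@H]1C(C)=CC[C@H]2C(C)(C)C(O[Si](C(C)C)(C(C)C)C(C)C)=CC[C@]12CO | intermediate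
21 | (13R)-13-(triethylsilyloxy)-3-(triisopropylsilyloxy)labda-2,7,14-trien-20-yl acetate | C=C[C@](C)(O[Si](CC)(CC)CC)CC[C@H]1C(C)=CC[C@H]2C(C)(C)C(O[Si](C(C)C)(C(C)C)C(C)C)=CC[C@]12COC(C)=O | intermediate
22 | (13R)-2α,3α-epoxy-13-(triethylsilyloxy)-3β-(triisopropylsilyloxy)labda-7,14-dien-20-yl acetate (not isolated) | C=C[C@](C)(O[Si](CC)(CC)CC)CC[C@H]1C(C)=CC[C@H]2C(C)(C)[C@]3(O[Si](C(C)C)(C(C)C)C(C)C)O[C@@H]3C[C@]12COC(C)=O | intermediate
23 | (13R)-2α-hydroxy-3-oxo-13-(triethylsilyloxy)labda-7,14-dien-20-yl acetate | C=C[C@](C)(O[Si](CC)(CC)CC)CC[C@H]1C(C)=CC[C@H]2C(C)(C)C(=O)[C@H](O)C[C@]12COC(C)=O | intermediate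
24 | (13R)-2α,3α-dihydroxy-13-(triethylsilyloxy)labda-7,14-dien-20-yl acetate | C=C[C@](C)(O[Si](CC)(CC)CC)CC[C@H]1C(C)=CC[C@H]2C(C)(C)[C@H](O)[C@H](O)C[C@]12COC(C)=O | intermediate
25 | angelic acid, (Z)-2-methylbut-2-enoic acid | C/C=C(/C)C(=O)O | starting material
26 | angelic 2,4,6-trichlorobenzoic anhydride | C/C=C(/C)C(=O)OC(=O)c1c(Cl)cc(Cl)cc1Cl | intermediate
27 | (13R)-20-acetoxy-3α-hydroxy-13-(triethylsilyloxy)labda-7,14-dien-2α-yl (Z)-2-methylbut-2-enoate | C=C[C@](C)(O[Si](CC)(CC)CC)CC[C@H]1C(C)=CC[C@H]2C(C)(C)[C@H](O)[C@H](OC(=O)/C(C)=C\C)C[C@]12COC(C)=O | intermediate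
28 | CNP0171655.1, (13R)-20-acetoxy-3α,13-dihydroxylabda-7,14-dien-2α-yl (Z)-2-methylbut-2-enoate | C=C[C@](C)(O)CC[C@H]1C(C)=CC[C@H]2C(C)(C)[C@H](O)[C@H](OC(=O)/C(C)=C\C)C[C@]12COC(C)=O | target

## Step count and risks

Total step count: 17 (15 on the main line plus the two reagent-forming side steps 7 and 15).
Longest linear sequence: 15 steps from (R)-linalool (steps 1–6, 8–14, 16, 17).

Steps most likely to fail:

**Step 8 (annulation).** The first conjugate addition joins a fully substituted enolate carbon to C5 and may be slow. The basic dienolate may instead remove a C6 proton of the lactone and trigger ring-opening elimination of the carboxylate, or ring closure may lag so that silylation traps open-chain material. The fallback sets out from 10 and 11 and swaps the anionic double Michael reaction for an acid-catalysed formal cycloaddition. Ketone 11 would be converted with i-Pr3SiOTf/Et3N into 4-methyl-3-(triisopropylsilyloxy)penta-1,3-diene F1. F1 and 10 would then be combined with catalytic triflimide HN(SO2CF3)2 (CH2Cl2, −78 °C; i-Pr3SiN(SO2CF3)2 formed in the flask) in a Mukaiyama–Michael/Michael sequence (formal Diels–Alder reaction), again anti to the C7 substituent. Silyl transfer regenerates the enol ether, so the route is rejoined at 16.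

**Step 10 (key rearrangement, fed by step 9).** Incomplete O-silylation of the hindered C10 enolate, or a boat transition state too congested for the quaternary C10–tertiary C9 bond to form, would leave ketene acetal that reverts to lactone on hydrolysis. The fallback sets out from 16 and keeps the same C9–C10 bond formation but uses the Claisen rearrangement of a 2-alkenyl dihydropyran. Reduction with i-Bu2AlH (toluene, −78 °C) would give lactol F2, and MeSO2Cl/Et3N would dehydrate it to the 3,4-dihydro-2H-pyran F3 (C10=C20 enol ether). Heating F3 (xylene, sealed tube, about 180 °C) should effect the [3,3] shift through the same enforced boat and give the C20 aldehyde F4. NaBH4 (MeOH, 0 °C) would then give 20, where the route is rejoined (steps 9–11 bypassed).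

**Step 13 (C2 oxidation).** The dioxirane may lose chemoselectivity and also epoxidise the C7=C8 alkene. Alternatively the silyloxy epoxide may undergo 1,4-silyl shift to the 2-O-silyl ketone before fluoride is added, after which the secondary silyl ether could not be removed without loss of the tertiary one. The fallback sets out from 21 and replaces epoxidation by enolate hydroxylation. Bu4NF (THF, −78 °C, then AcOH) would cleave the enol silyl ether, which is far more labile than the tertiary alkyl silyl ether, to give 3-ketone F5. KN(SiMe3)2 (THF, −78 °C) would regenerate the C2/C3 enolate (C4 is quaternary; the ketone is more acidic than the acetate). 2-(Phenylsulfonyl)-3-phenyloxaziridine, which does not epoxidise alkenes, would hydroxylate it from the α face, and the route is rejoined at 23.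

Further compounds
F1 | step 8 | 4-methyl-3-(triisopropylsilyloxy)penta-1,3-diene | C=CC(O[Si](C(C)C)(C(C)C)C(C)C)=C(C)C
F2 | step 10 | lactol from 16 (C20 hemiacetal, anomeric mixture) | OC1O[C@H](/C(C)=C/CC[C@@](C)(O[Si](CC)(CC)CC)C=C)C[C@H]2C(C)(C)C(O[Si](C(C)C)(C(C)C)C(C)C)=CC[C@@H]12
F3 | step 10 | 5,5-dimethyl-3-[(2E,6R)-6-methyl-6-(triethylsilyloxy)octa-2,7-dien-2-yl]-6-(triisopropylsilyloxy)-4,4a,5,8-tetrahydro-3H-isochromene | C1=C2CC=C(O[Si](C(C)C)(C(C)C)C(C)C)C(C)(C)[C@@H]2C[C@@H](/C(C)=C/CC[C@@](C)(O[Si](CC)(CC)CC)C=C)O1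
F4 | step 10 | (13R)-13-(triethylsilyloxy)-3-(triisopropylsilyloxy)labda-2,7,14-trien-20-al | C=C[C@](C)(O[Si](CC)(CC)CC)CC[C@H]1C(C)=CC[C@H]2C(C)(C)C(O[Si](C(C)C)(C(C)C)C(C)C)=CC[C@]12C=O
F5 | step 13 | (13R)-3-oxo-13-(triethylsilyloxy)labda-7,14-dien-20-yl acetate | C=C[C@](C)(O[Si](CC)(CC)CC)CC[C@H]1C(C)=CC[C@H]2C(C)(C)C(=O)CC[C@]12COC(C)=O
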